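## Retrosynthetic overview

1. Target ⇐ global desilylation ⇐ one-pot SmI2 reductive C1–C5 aldol and 5-O-acylation of an acyclic 1,2-diketo-aldehyde (a 4,5-seco-germacranolide mimic). Ring B (the cycloheptane) closes last through the biosynthetic C1→C5 bond.
2. Diketo-aldehyde ⇐ double unmasking (dithiane → C2=O, glycol → C5HO) ⇐ reagent-controlled syn-aldol (C9–C10) of a dithiane-masked ethyl ketone with a lactone aldehyde.
3. Lactone aldehyde ⇐ cis-α-methylene-γ-butyrolactone ⇐ indium allylation of (S)-glyceraldehyde acetonide with a Baylis–Hillman-derived (Z)-bromide, then O6→C12 lactonisation. Ring A (the lactone) closes first, before the carbocycle.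
4. Dithianyl ketone ⇐ 1,3-dithiane + (S)-propylene oxide + N-methoxy-N-methylpropanamide.

Assumption: the target is treated as a 4,5-seco-guaiane (xanthane-type) 6,12-olide whose carbocycle arises in the plant by C1→C5 aldol closure of a 4,5-seco-germacranolide keto-aldehyde and whose lactone arises by O6→C12 acyl closure.

Numbering in the text is sesquiterpene numbering: ring B = C1, C5–C10; side chain C2–C4 and C15; lactone C11–C13; ring methyl C14. TBS = tert-butyldimethylsilyl.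

## Route

Step 1
Reactants: 1 1,3-dithiane; 2 (S)-2-methyloxirane
Product: 5 tert-butyl{[(2S)-1-(1,3-dithian-2-yl)propan-2-yl]oxy}dimethylsilane, via 2-lithio-1,3-dithiane 3 (not isolated), via lithium alkoxide 4 (not isolated)
Conditions: n-BuLi, THF, −30 °C; 2, −30 → 0 °C; then TBSCl, DMPU, rt
Reagents that add atoms: tert-butyldimethylsilyl chloride, CC(C)(C)[Si](C)(C)Cl
Why: Corey–Seebach lithiation and SN2 opening of the epoxide at its CH2 terminus leave the C4 stereocentre of 2 untouched (S), and the lithium alkoxide is silylated in the same pot.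

Step 2
Reactants: 5; 6 N-methoxy-N-methylpropanamide
Product: 8 1-{2-[(2S)-2-(tert-butyldimethylsilyloxy)propyl]-1,3-dithian-2-yl}propan-1-one, via lithiated dithiane 7 (not isolated)
Conditions: t-BuLi, THF/HMPA (9:1), −78 °C; then 6, −78 → −40 °C; H2O
Reagents that add atoms: none
Why: A second Corey–Seebach lithiation and Weinreb acylation (chelated tetrahedral intermediate, no over-addition) give an ethyl ketone whose only enolisable position is the future C10, with the dithiane carbon as the masked C2 carbonyl.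

Step 3
Reactants: 9 3-(tert-butyldimethylsilyloxy)propanal; 10 methyl acrylate
Product: 11 methyl 5-(tert-butyldimethylsilyloxy)-3-hydroxy-2-methylidenepentanoate (racemic)
Conditions: DABCO (0.5 equiv), neat 10 (5 equiv), rt, 5 d
Reagents that add atoms: none
Why: The Morita–Baylis–Hillman reaction attaches the C11–C13 acrylate to the future C7; the racemic carbinol centre is erased in step 4.

Step 4
Reactants: 11
Product: 12 methyl (2Z)-2-(bromomethyl)-5-(tert-butyldimethylsilyloxy)pent-2-enoate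
Conditions: NBS, Me2S, CH2Cl2, 0 °C → rt
Reagents that add atoms: N-bromosuccinimide, O=C1CCC(=O)N1Br
Why: Corey–Kim-type activation and SN2′ bromide transposition give the conjugated trisubstituted allyl bromide with the alkyl group trans to the ester (Z).

Step 5
Reactants: 12; 13 (4S)-2,2-dimethyl-1,3-dioxolane-4-carbaldehyde
Product: 15 (4S,5R)-4-[2-(tert-butyldimethylsilyloxy)ethyl]-5-[(4S)-2,2-dimethyl-1,3-dioxolan-4-yl]-3-methylideneoxolan-2-one (cis-lactone; ring A), via hydroxy ester 14 (not isolated)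
Conditions: indium powder, THF/H2O (1:1), rt; then PPTS (cat.), toluene, 60 °C
Reagents that add atoms: none
Why: In this Barbier allylation the (Z)-γ-substituted 2-(methoxycarbonyl)allylindium adds through a chair transition state at its γ-carbon, syn-selectively (C6/C7, hence the cis lactone) and Felkin–Anh anti to the dioxolane oxygen of 13 (6R,7S); the γ-hydroxy acrylate then lactonises O6→C12 as in the biosynthetic closure of ring A.

Step 6
Reactants: 15
Product: 16 (4S,5R)-5-[(4S)-2,2-dimethyl-1,3-dioxolan-4-yl]-4-(2-hydroxyethyl)-3-methylideneoxolan-2-one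
Conditions: HF·pyridine, pyridine, THF, 0 °C
Reagents that add atoms: none
Why: Buffered fluoride desilylation frees the primary alcohol and leaves the acetonide and the α-methylene lactone intact.

Step 7
Reactants: 16
Product: 17 [(2R,3S)-2-[(4S)-2,2-dimethyl-1,3-dioxolan-4-yl]-4-methylidene-5-oxooxolan-3-yl]acetaldehyde
Conditions: Dess–Martin periodinane, pyridine, CH2Cl2, 0 °C → rt
Reagents that add atoms: none
Why: Dess–Martin oxidation under buffered, non-basic conditions gives the C9 aldehyde without moving the exocyclic alkene into the ring.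

Step 8
Reactants: 8; 17
Product: 19 (4S,5R)-4-[(2R,3S)-4-{2-[(2S)-2-(tert-butyldimethylsilyloxy)propyl]-1,3-dithian-2-yl}-2-hydroxy-3-methyl-4-oxobutyl]-5-[(4S)-2,2-dimethyl-1,3-dioxolan-4-yl]-3-methylideneoxolan-2-one, via Z-enol borinate 18 (not isolated)
Conditions: 8, (−)-Ipc2BOTf [from (+)-α-pinene], i-Pr2NEt, CH2Cl2, −78 °C, 3 h; then 17, −78 → −20 °C; MeOH/pH 7 buffer work-up (no peroxide)
Reagents that add atoms: none
Why: In this Paterson syn-aldol the (Z)-enol diisopinocampheylborinate reacts through a Zimmerman–Traxler chair (syn C9/C10) and the (−)-Ipc ligands direct attack to the si face of the aldehyde (9R,10S, the facial sense recalled from precedent with simple ethyl ketones); the peroxide-free work-up spares the dithiane and the methylene lactone.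

Step 9
Reactants: 19
Product: 20 (4S,5R)-4-[(2R,3S)-2-(tert-butyldimethylsilyloxy)-4-{2-[(2S)-2-(tert-butyldimethylsilyloxy)propyl]-1,3-dithian-2-yl}-3-methyl-4-oxobutyl]-5-[(4S)-2,2-dimethyl-1,3-dioxolan-4-yl]-3-methylideneoxolan-2-one
Conditions: TBSOTf, 2,6-lutidine, CH2Cl2, −78 °C
Reagents that add atoms: tert-butyldimethylsilyl triflate, CC(C)(C)[Si](C)(C)OS(=O)(=O)C(F)(F)F
Why: Silylation blocks O9 so that it cannot later form a lactol with C5 or a hemiketal with C2, and stops retro-aldol.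

Step 10
Reactants: 20
Product: 21 (4S,5R)-4-[(2R,3S)-2-(tert-butyldimethylsilyloxy)-4-{2-[(2S)-2-(tert-butyldimethylsilyloxy)propyl]-1,3-dithian-2-yl}-3-methyl-4-oxobutyl]-5-[(1S)-1,2-dihydroxyethyl]-3-methylideneoxolan-2-one
Conditions: Zn(NO3)2·6H2O, MeCN, 50 °C
Reagents that add atoms: none
Why: Mild Lewis-acid hydrolysis is selective for the terminal isopropylidene acetal; the secondary silyl ethers and the dithiane survive.

Step 11
Reactants: 21
Product: 22 (2R,3S)-3-[(2R,3S,7S)-2,7-bis(tert-butyldimethylsilyloxy)-3-methyl-4,5-dioxooctyl]-4-methylidene-5-oxooxolane-2-carbaldehyde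
Conditions: PhI(O2CCF3)2 (3 equiv), MeCN/H2O (9:1), 0 °C, 20 min; used crude
Reagents that add atoms: water, O
Why: One trivalent-iodine reagent does two jobs, glycol fission to the C5 aldehyde (the counterpart of the 4,5-scission) and oxidative dithiane hydrolysis to the C2 ketone; no stereocentre is touched and the 1,2-diketone is inert to this oxidant.

Step 12
Reactants: 22; 23 (2S)-2-methylbutanoic anhydride
Product: 26 (3aS,5R,6S,7S,8S,8aR)-5-(tert-butyldimethylsilyloxy)-7-[(3S)-3-(tert-butyldimethylsilyloxy)butanoyl]-7-hydroxy-6-methyl-3-methylidene-2-oxooctahydro-2H-cyclohepta[b]furan-8-yl (2S)-2-methylbutanoate, via samarium enediolate 24 (not isolated), via samarium aldolate 25 (not isolated)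
Conditions: SmI2 (2.2 equiv), THF, −78 °C, 30 min; then 23 (3 equiv), −78 → −30 °C
Reagents that add atoms: none
Why: Proposed new method: SmI2 reduces the s-trans 1,2-diketone (far faster than the aliphatic aldehyde or the acrylate at −78 °C) to the (E)-enediolate, whose C1 adds to the C5 aldehyde in an aldolase-like 7-exo aldol that copies the C1→C5 closure of ring B; a chair Zimmerman–Traxler transition state with samarium bridging O2 and O5 and chelated by the lactone oxygen O6 puts O5 trans to both O1 and O6 (5S), allylic 1,3-strain (C10–H eclipsing C1=C2) brings C5 in anti to the C10 methyl (1S), and the secondary aldolate is acylated in situ while the hindered tertiary one is not; the closest known reactions are SmI2 Reformatsky and aldol cyclisations to medium rings and additions of tin or samarium enediolates of 1,2-diketones to aldehydes.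

Step 13
Reactants: 26
Product: 27 (3aS,5R,6S,7S,8S,8aR)-5,7-dihydroxy-7-[(3S)-3-hydroxybutanoyl]-6-methyl-3-methylidene-2-oxooctahydro-2H-cyclohepta[b]furan-8-yl (2S)-2-methylbutanoate (CNP0291806.1)
Conditions: HF (48% aq.), MeCN, 0 °C → rt
Reagents that add atoms: none
Why: Acidic fluoride desilylation removes both silyl ethers without acyl migration or retro-aldol, and because C1 is quaternary the β-acyloxy ketone cannot eliminate.

## Compound list

1 | 1,3-dithiane | C1CSCSC1 | starting material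
2 | (S)-2-methyloxirane ((S)-propylene oxide) | C[C@H]1CO1 | starting material
3 | 2-lithio-1,3-dithiane | [Li]C1SCCCS1 | intermediate
4 | lithium (2S)-1-(1,3-dithian-2-yl)propan-2-olate | C1CSC(SC1)C[C@H](C)O[Li] | intermediate
5 | tert-butyl{[(2S)-1-(1,3-dithian-2-yl)propan-2-yl]oxy}dimethylsilane | C1CSC(SC1)C[C@H](C)O[Si](C)(C)C(C)(C)C | intermediate
6 | N-methoxy-N-methylpropanamide | CCC(=O)N(C)OC | starting material
7 | 2-lithio derivative of 5 | [Li]C1(C[C@H](C)O[Si](C)(C)C(C)(C)C)SCCCS1 | intermediate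
8 | 1-{2-[(2S)-2-(tert-butyldimethylsilyloxy)propyl]-1,3-dithian-2-yl}propan-1-one | CCC(=O)C1(C[C@H](C)O[Si](C)(C)C(C)(C)C)SCCCS1 | intermediate
9 | 3-(tert-butyldimethylsilyloxy)propanal | O=CCCO[Si](C)(C)C(C)(C)C | starting material
10 | methyl acrylate | C=CC(=O)OC | starting material
11 | methyl 5-(tert-butyldimethylsilyloxy)-3-hydroxy-2-methylidenepentanoate (racemic) | C=C(C(=O)OC)C(O)CCO[Si](C)(C)C(C)(C)C | intermediate
12 | methyl (2Z)-2-(bromomethyl)-5-(tert-butyldimethylsilyloxy)pent-2-enoate | COC(=O)/C(CBr)=C/CCO[Si](C)(C)C(C)(C)C | intermediate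
13 | (4S)-2,2-dimethyl-1,3-dioxolane-4-carbaldehyde ((S)-glyceraldehyde acetonide) | O=C[C@@H]1COC(C)(C)O1 | starting material
14 | methyl (3S,4R)-3-[2-(tert-butyldimethylsilyloxy)ethyl]-4-[(4S)-2,2-dimethyl-1,3-dioxolan-4-yl]-4-hydroxy-2-methylidenebutanoate | C=C(C(=O)OC)[C@H](CCO[Si](C)(C)C(C)(C)C)[C@@H](O)[C@@H]1COC(C)(C)O1 | intermediate
15 | (4S,5R)-4-[2-(tert-butyldimethylsilyloxy)ethyl]-5-[(4S)-2,2-dimethyl-1,3-dioxolan-4-yl]-3-methylideneoxolan-2-one | C=C1C(=O)O[C@@H]([C@@H]2COC(C)(C)O2)[C@H]1CCO[Si](C)(C)C(C)(C)C | intermediate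
16 | (4S,5R)-5-[(4S)-2,2-dimethyl-1,3-dioxolan-4-yl]-4-(2-hydroxyethyl)-3-methylideneoxolan-2-one | C=C1C(=O)O[C@@H]([C@@H]2COC(C)(C)O2)[C@H]1CCO | intermediate
17 | [(2R,3S)-2-[(4S)-2,2-dimethyl-1,3-dioxolan-4-yl]-4-methylidene-5-oxooxolan-3-yl]acetaldehyde | C=C1C(=O)O[C@@H]([C@@H]2COC(C)(C)O2)[C@H]1CC=O | intermediate
18 | (Z)-enol diisopinocampheylborinate of 8 | C/C=C(\OB([C@@H]1C[C@@H]2C[C@H]([C@H]1C)C2(C)C)[C@@H]3C[C@@H]4C[C@H]([C@H]3C)C4(C)C)C5(C[C@H](C)O[Si](C)(C)C(C)(C)C)SCCCS5 | intermediate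
19 | (4S,5R)-4-[(2R,3S)-4-{2-[(2S)-2-(tert-butyldimethylsilyloxy)propyl]-1,3-dithian-2-yl}-2-hydroxy-3-methyl-4-oxobutyl]-5-[(4S)-2,2-dimethyl-1,3-dioxolan-4-yl]-3-methylideneoxolan-2-one | C=C1C(=O)O[C@@H]([C@@H]2COC(C)(C)O2)[C@H]1C[C@@H](O)[C@H](C)C(=O)C3(C[C@H](C)O[Si](C)(C)C(C)(C)C)SCCCS3 | intermediate
20 | 9-O-TBS ether of 19 | C=C1C(=O)O[C@@H]([C@@H]2COC(C)(C)O2)[C@H]1C[C@@H](O[Si](C)(C)C(C)(C)C)[C@H](C)C(=O)C3(C[C@H](C)O[Si](C)(C)C(C)(C)C)SCCCS3 | intermediate
21 | (4S,5R)-4-[(2R,3S)-2-(tert-butyldimethylsilyloxy)-4-{2-[(2S)-2-(tert-butyldimethylsilyloxy)propyl]-1,3-dithian-2-yl}-3-methyl-4-oxobutyl]-5-[(1S)-1,2-dihydroxyethyl]-3-methylideneoxolan-2-one | C=C1C(=O)O[C@@H]([C@@H](O)CO)[C@H]1C[C@@H](O[Si](C)(C)C(C)(C)C)[C@H](C)C(=O)C3(C[C@H](C)O[Si](C)(C)C(C)(C)C)SCCCS3 | intermediate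
22 | (2R,3S)-3-[(2R,3S,7S)-2,7-bis(tert-butyldimethylsilyloxy)-3-methyl-4,5-dioxooctyl]-4-methylidene-5-oxooxolane-2-carbaldehyde | C=C1C(=O)O[C@@H](C=O)[C@H]1C[C@@H](O[Si](C)(C)C(C)(C)C)[C@H](C)C(=O)C(=O)C[C@H](C)O[Si](C)(C)C(C)(C)C | intermediate
23 | (2S)-2-methylbutanoic anhydride | CC[C@H](C)C(=O)OC(=O)[C@@H](C)CC | starting material
24 | bis(diiodosamarium) (E)-enediolate of 22 | C=C1C(=O)O[C@@H](C=O)[C@H]1C[C@@H](O[Si](C)(C)C(C)(C)C)[C@H](C)/C(O[Sm](I)I)=C(\O[Sm](I)I)C[C@H](C)O[Si](C)(C)C(C)(C)C | intermediate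
25 | bis(diiodosamarium) 1,5-diolate of the cyclised aldol | C=C1C(=O)O[C@@H]2[C@H]1C[C@@H](O[Si](C)(C)C(C)(C)C)[C@H](C)[C@@](O[Sm](I)I)(C(=O)C[C@H](C)O[Si](C)(C)C(C)(C)C)[C@H]2O[Sm](I)I | intermediate
26 | (3aS,5R,6S,7S,8S,8aR)-5-(tert-butyldimethylsilyloxy)-7-[(3S)-3-(tert-butyldimethylsilyloxy)butanoyl]-7-hydroxy-6-methyl-3-methylidene-2-oxooctahydro-2H-cyclohepta[b]furan-8-yl (2S)-2-methylbutanoate | C=C1C(=O)O[C@@H]2[C@H]1C[C@@H](O[Si](C)(C)C(C)(C)C)[C@H](C)[C@@](O)(C(=O)C[C@H](C)O[Si](C)(C)C(C)(C)C)[C@H]2OC(=O)[C@@H](C)CC | intermediate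
27 | (3aS,5R,6S,7S,8S,8aR)-5,7-dihydroxy-7-[(3S)-3-hydroxybutanoyl]-6-methyl-3-methylidene-2-oxooctahydro-2H-cyclohepta[b]furan-8-yl (2S)-2-methylbutanoate | C=C1C(=O)O[C@@H]2[C@H]1C[C@@H](O)[C@H](C)[C@@](O)(C(=O)C[C@H](C)O)[C@H]2OC(=O)[C@@H](C)CC | target

## Step count and risks

Total steps: 13. Longest linear sequence: 11 (steps 3–13, from 9 and 10); the ketone arm 1 → 8 takes 2 steps and joins at step 8.

The three steps most likely to fail:

**Step 12 (ring-B closure).** The enediolate geometry and therefore the C1/C5 relationship are unproven, the samarium could cleave the α-acyloxy aldehyde, and the in-situ acylation may be slow. The fallback replaces the closed metal-enediolate aldol by an open Mukaiyama aldol. Setting out from 22, Zn dust and Me3SiCl (THF, 0 °C) reduce the diketone to the bis(trimethylsilyl) enediol ether F1. BF3·OEt2 (CH2Cl2, −78 °C) then closes ring B through a dipole-minimised open transition state (C1–OSi anti to the activated C5=O) to the 1-O-trimethylsilyl β-hydroxy ketone F2. Yamaguchi esterification with (S)-2-methylbutanoic acid (2,4,6-trichlorobenzoyl chloride, Et3N, DMAP, toluene) gives the 1-O-trimethylsilyl ester F3. The conditions of step 13 remove all three silyl groups, and the route is rejoined at 27.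

**Step 11 (double unmasking).** The glycol may cleave sluggishly in wet MeCN, or the sensitive diketo-aldehyde may degrade under the acid released. The fallback splits the step into two mechanistically different operations. Setting out from 21, Pb(OAc)4 (CH2Cl2, −40 °C) cleaves the glycol while the dithiane stays on, giving the aldehyde dithiane F4. Non-oxidative S-alkylative hydrolysis (MeI, CaCO3, MeCN/H2O, 40 °C) then frees the C2 ketone, and the route is rejoined at 22.

**Step 8 (reagent-controlled aldol).** The hindered dithianyl ketone may enolise poorly with the bulky boron triflate, or give low facial selectivity on the β-branched aldehyde. The fallback builds C9/C10 by crotylation and the diketone by alkene oxidation, with no dithiane. Setting out from 17, the (Z)-crotylboronate of diisopropyl (R,R)-tartrate (4 Å sieves, toluene, −78 °C; the tartrate enantiomer is chosen for si-face attack) gives the syn homoallylic alcohol F5, and TBSOTf/2,6-lutidine gives its silyl ether F6. Separately, 2 is opened with vinylmagnesium bromide and CuI (cat.) to (2S)-pent-4-en-2-ol F7, which is silylated (TBSCl, imidazole) to F8. Cross-metathesis of F6 with F8 (second-generation Grubbs catalyst, CH2Cl2, 40 °C) gives the (E)-alkene F9. OsO4 (cat.)/NMO dihydroxylates this electron-rich alkene in preference to the α-methylene lactone to give the diol F10, and IBX (EtOAc, 70 °C) oxidises it to the diketone acetonide F11. Zn(NO3)2·6H2O (MeCN, 50 °C) gives the diketone diol F12, and PhI(OAc)2 (CH2Cl2, rt) cleaves the glycol, rejoining the route at 22.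

## Further compounds

F1 | step 12 | bis(trimethylsilyl) enediol ether of 22 (E/Z mixture) | C=C1C(=O)O[C@@H](C=O)[C@H]1C[C@@H](O[Si](C)(C)C(C)(C)C)[C@H](C)C(O[Si](C)(C)C)=C(O[Si](C)(C)C)C[C@H](C)O[Si](C)(C)C(C)(C)C
F2 | step 12 | (3aS,5R,6S,7S,8S,8aR)-5-(tert-butyldimethylsilyloxy)-7-[(3S)-3-(tert-butyldimethylsilyloxy)butanoyl]-8-hydroxy-6-methyl-3-methylidene-7-(trimethylsilyloxy)octahydro-2H-cyclohepta[b]furan-2-one | C=C1C(=O)O[C@@H]2[C@H]1C[C@@H](O[Si](C)(C)C(C)(C)C)[C@H](C)[C@@](O[Si](C)(C)C)(C(=O)C[C@H](C)O[Si](C)(C)C(C)(C)C)[C@H]2O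
F3 | step 12 | 1-O-trimethylsilyl ether of 26 | C=C1C(=O)O[C@@H]2[C@H]1C[C@@H](O[Si](C)(C)C(C)(C)C)[C@H](C)[C@@](O[Si](C)(C)C)(C(=O)C[C@H](C)O[Si](C)(C)C(C)(C)C)[C@H]2OC(=O)[C@@H](C)CC
F4 | step 11 | (2R,3S)-3-[(2R,3S)-2-(tert-butyldimethylsilyloxy)-4-{2-[(2S)-2-(tert-butyldimethylsilyloxy)propyl]-1,3-dithian-2-yl}-3-methyl-4-oxobutyl]-4-methylidene-5-oxooxolane-2-carbaldehyde | C=C1C(=O)O[C@@H](C=O)[C@H]1C[C@@H](O[Si](C)(C)C(C)(C)C)[C@H](C)C(=O)C3(C[C@H](C)O[Si](C)(C)C(C)(C)C)SCCCS3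
F5 | step 8 | (4S,5R)-5-[(4S)-2,2-dimethyl-1,3-dioxolan-4-yl]-4-[(2R,3R)-2-hydroxy-3-methylpent-4-en-1-yl]-3-methylideneoxolan-2-one | C=C1C(=O)O[C@@H]([C@@H]2COC(C)(C)O2)[C@H]1C[C@@H](O)[C@H](C)C=C
F6 | step 8 | TBS ether of F5 | C=C1C(=O)O[C@@H]([C@@H]2COC(C)(C)O2)[C@H]1C[C@@H](O[Si](C)(C)C(C)(C)C)[C@H](C)C=C
F7 | step 8 | (2S)-pent-4-en-2-ol | C=CC[C@H](C)O
F8 | step 8 | tert-butyldimethyl[(2S)-pent-4-en-2-yloxy]silane | C=CC[C@H](C)O[Si](C)(C)C(C)(C)C
F9 | step 8 | (4S,5R)-4-[(2R,3R,4E,7S)-2,7-bis(tert-butyldimethylsilyloxy)-3-methyloct-4-en-1-yl]-5-[(4S)-2,2-dimethyl-1,3-dioxolan-4-yl]-3-methylideneoxolan-2-one | C=C1C(=O)O[C@@H]([C@@H]2COC(C)(C)O2)[C@H]1C[C@@H](O[Si](C)(C)C(C)(C)C)[C@H](C)/C=C/C[C@H](C)O[Si](C)(C)C(C)(C)C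
F10 | step 8 | 4,5-diol from F9 (mixture at the two new carbinol centres, both oxidised next) | C=C1C(=O)O[C@@H]([C@@H]2COC(C)(C)O2)[C@H]1C[C@@H](O[Si](C)(C)C(C)(C)C)[C@H](C)C(O)C(O)C[C@H](C)O[Si](C)(C)C(C)(C)C
F11 | step 8 | (4S,5R)-4-[(2R,3S,7S)-2,7-bis(tert-butyldimethylsilyloxy)-3-methyl-4,5-dioxooctyl]-5-[(4S)-2,2-dimethyl-1,3-dioxolan-4-yl]-3-methylideneoxolan-2-one | C=C1C(=O)O[C@@H]([C@@H]2COC(C)(C)O2)[C@H]1C[C@@H](O[Si](C)(C)C(C)(C)C)[C@H](C)C(=O)C(=O)C[C@H](C)O[Si](C)(C)C(C)(C)C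
F12 | step 8 | (4S,5R)-4-[(2R,3S,7S)-2,7-bis(tert-butyldimethylsilyloxy)-3-methyl-4,5-dioxooctyl]-5-[(1S)-1,2-dihydroxyethyl]-3-methylideneoxolan-2-one | C=C1C(=O)O[C@@H]([C@@H](O)CO)[C@H]1C[C@@H](O[Si](C)(C)C(C)(C)C)[C@H](C)C(=O)C(=O)C[C@H](C)O[Si](C)(C)C(C)(C)C
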